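The target is the all-cis oxolane (2R,3R,4R). Its ring is O1–C2–C3–C4–C5, with the trimethoxyphenyl group on C2, C9H2OH on C3 and the C7′H2 veratryl arm on C4, all on one face.
Enabling feature: C3 and C4 are neighbouring ring carbons, each with one H and one one-carbon arm, and the arms are cis. The C3–C4 bond can therefore be traced back to a tetrasubstituted C3=C4 alkene in a 2,5-dihydrofuran whose only stereocentre is C2.
Cuts, in order: the two C–H bonds at C3 and C4 (hydrogenation), C3=C4 (ring-closing metathesis), O1–C5 (Williamson ether), C2–C3 (Morita–Baylis–Hillman) and aryl–C7′ (copper-catalysed Grignard coupling).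
Forward: the benzylallyl chloride and the silylated allylic alcohol are made separately and joined at O1–C5. The single ring is then closed at C3=C4, the silyl group is removed and the alkene is saturated.
Stereochemistry: C2 comes from a Sharpless kinetic resolution of the racemic allylic alcohol. C3 and C4 come from a hydroxyl-assisted syn hydrogenation on the face opposite the C2 aryl group.
Key step: step 7

Remark: the label at C2 reads S while C3 is an alkene carbon bearing CH2O (compounds 10–14) and R once C3 is saturated (15). The arrangement in space does not change.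
Assumption: the empirical enantiomer rule of the titanium–tartrate resolution is taken to hold for this 2-substituted 1-arylallyl alcohol.

Step 1
Reactants: 1 4-bromo-1,2-dimethoxybenzene; 2 3-chloro-2-(chloromethyl)prop-1-ene
Product: 4 4-[2-(chloromethyl)prop-2-en-1-yl]-1,2-dimethoxybenzene, via (3,4-dimethoxyphenyl)magnesium bromide 3 (not isolated)
Conditions: Mg, THF, reflux; then added to 2 (3 equiv), Li2CuCl4 (3 mol %), THF, −20 to 0 °C
Reagents that add atoms: magnesium, [Mg] (retained only in 3)
Why: Copper-catalysed allylic substitution of a Grignard reagent, in which SN2 and SN2′ attack on the symmetric dichloride give the same product and the excess of 2 holds back a second displacement.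

Step 2
Reactants: 5 3,4,5-trimethoxybenzaldehyde; 6 methyl acrylate
Product: 7 (±)-methyl 2-[hydroxy(3,4,5-trimethoxyphenyl)methyl]prop-2-enoate
Conditions: DABCO (0.5 equiv), 6 (5 equiv), MeOH, rt, several days
Reagents that add atoms: none
Why: Morita–Baylis–Hillman reaction, in which the amine adds to the acrylate, the resulting enolate attacks the aldehyde to form C2–C3 and loss of the amine restores the alkene; the carbinol centre forms as a racemate and is resolved in step 5.

Step 3
Reactants: 7 (±)-methyl 2-[hydroxy(3,4,5-trimethoxyphenyl)methyl]prop-2-enoate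
Product: 8 (±)-2-methylidene-1-(3,4,5-trimethoxyphenyl)propane-1,3-diol
Conditions: iBu2AlH (4 equiv), CH2Cl2, −78 to 0 °C; aqueous potassium sodium tartrate
Reagents that add atoms: none
Why: 1,2-Reduction of an α,β-unsaturated ester by a dialkylaluminium hydride, which after deprotonating the free hydroxyl takes the ester to the primary allylic alcohol without touching the 1,1-disubstituted alkene or the aryl methyl ethers.

Step 4
Reactants: 8 (±)-2-methylidene-1-(3,4,5-trimethoxyphenyl)propane-1,3-diol
Product: 9 (±)-2-{[(triisopropylsilyl)oxy]methyl}-1-(3,4,5-trimethoxyphenyl)prop-2-en-1-ol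
Conditions: iPr3SiCl (1.05 equiv), imidazole (2 equiv), CH2Cl2, 0 °C to rt
Reagents that add atoms: triisopropylsilyl chloride, CC(C)[Si](Cl)(C(C)C)C(C)C
Why: Chemoselective silylation of a diol, in which the hindered chlorosilane takes the open primary allylic hydroxyl well ahead of the secondary benzylic one.

Step 5
Reactants: 9 (±)-2-{[(triisopropylsilyl)oxy]methyl}-1-(3,4,5-trimethoxyphenyl)prop-2-en-1-ol
Product: 10 (1S)-2-{[(triisopropylsilyl)oxy]methyl}-1-(3,4,5-trimethoxyphenyl)prop-2-en-1-ol
Conditions: Ti(OiPr)4 (0.2 equiv), D-(−)-diisopropyl tartrate (0.24 equiv), tBuOOH (0.6 equiv, decane), 4 Å MS, CH2Cl2, −20 °C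
Reagents that add atoms: none
Why: Sharpless kinetic resolution of a secondary allylic alcohol, in which by the empirical rule of the titanium–tartrate epoxidation the D-(−)-tartrate catalyst oxidises the (R)-alcohol much faster, so the (R)-half is removed as its epoxy alcohol and the (S)-alcohol, which carries the C2 configuration of the target, is recovered by chromatography.

Step 6
Reactants: 10 (1S)-2-{[(triisopropylsilyl)oxy]methyl}-1-(3,4,5-trimethoxyphenyl)prop-2-en-1-ol; 4 4-[2-(chloromethyl)prop-2-en-1-yl]-1,2-dimethoxybenzene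
Product: 12 (S)-2-(3,4-dimethoxybenzyl)allyl 2-{[(triisopropylsilyl)oxy]methyl}-1-(3,4,5-trimethoxyphenyl)allyl ether, via sodium alkoxide 11 (not isolated)
Conditions: NaH (1.3 equiv), THF/DMF, 0 °C; then 4 (1.3 equiv), 0 °C to rt
Reagents that add atoms: sodium hydride, [Na+].[H-] (sodium retained only in 11)
Why: Williamson ether synthesis, in which the pre-formed secondary alkoxide displaces the primary allylic chloride to form O1–C5, no bond to C2 is broken so its configuration is kept, and the bulky triisopropylsilyl group resists the alkoxide-induced 1,5 O-to-O silyl shift that smaller silyl ethers of 1,3-diols undergo.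

Step 7
Reactants: 12 (S)-2-(3,4-dimethoxybenzyl)allyl 2-{[(triisopropylsilyl)oxy]methyl}-1-(3,4,5-trimethoxyphenyl)allyl ether
Product: 13 (2S)-4-(3,4-dimethoxybenzyl)-3-{[(triisopropylsilyl)oxy]methyl}-2-(3,4,5-trimethoxyphenyl)-2,5-dihydrofuran
Conditions: RuCl2[1,3-bis(2-methylphenyl)imidazolidin-2-ylidene](=CH-C6H4-2-OiPr) (second-generation Hoveyda–Grubbs type, 5–10 mol % in portions), 1,4-benzoquinone (10 mol %), toluene (0.01 M), 80 °C, argon sparge
Reagents that add atoms: none
Why: Olefin metathesis through ruthenacyclobutanes: the ruthenium carbene first exchanges with the less crowded 2-benzylallyl alkene to place a disubstituted alkylidene on C4, this adds to the C3 methylidene alkene in a (2+2) step, and cycloreversion releases the C3=C4 alkene and Ru=CH2, so that the two terminal CH2 groups leave as ethylene. The closest known reaction type is the ring-closing metathesis of bis(2-substituted allyl) ethers to 3,4-disubstituted 2,5-dihydrofurans with second-generation ruthenium catalysts, and the N-o-tolyl carbene ligand is chosen because its open metal pocket accepts geminally disubstituted alkenes better than the mesityl ligand. The one ring closed is the five-membered O1–C2–C3=C4–C5 ring, closed at C3=C4 with the new alkene endocyclic and the two alkenes held three atoms apart by the C2–O1–C5 tether. No stereocentre is formed and no bond to C2 takes part, so the configuration of 12 passes unchanged into 13. The step needs ring closure to outrun dimerisation and ruthenium hydride-induced migration of the allyl ether alkenes: the short tether and high dilution secure the first, while benzoquinone and the sweeping out of ethylene secure the second.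

Step 8
Reactants: 13 (2S)-4-(3,4-dimethoxybenzyl)-3-{[(triisopropylsilyl)oxy]methyl}-2-(3,4,5-trimethoxyphenyl)-2,5-dihydrofuran
Product: 14 [(2S)-4-(3,4-dimethoxybenzyl)-2-(3,4,5-trimethoxyphenyl)-2,5-dihydrofuran-3-yl]methanol
Conditions: Bu4NF (1.2 equiv), THF, 0 °C to rt, under argon
Reagents that add atoms: none
Why: Fluoride-induced cleavage of a silyl ether, driven by the strong Si–F bond, in a non-acidic medium that spares the doubly activated (benzylic, allylic) C2–O1 bond and thus the C2 configuration.

Step 9
Reactants: 14 [(2S)-4-(3,4-dimethoxybenzyl)-2-(3,4,5-trimethoxyphenyl)-2,5-dihydrofuran-3-yl]methanol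
Product: 15 [(2R,3R,4R)-4-(3,4-dimethoxybenzyl)-2-(3,4,5-trimethoxyphenyl)oxolan-3-yl]methanol (CNP0107562.2; aryl, CH2OH and benzyl all cis)
Conditions: [Ir(cod)(PCy3)(py)]PF6 (5 mol %), H2 (10 bar), CH2Cl2, rt
Reagents that add atoms: none
Why: Hydroxyl-directed homogeneous hydrogenation of an allylic alcohol, in which the cationic iridium centre binds the C9 hydroxyl and so speeds up the otherwise sluggish tetrasubstituted alkene, and because the freely rotating CH2OH arm can reach either face the choice is made by the C2 aryl group, so both hydrogens are delivered syn to the face it leaves open, which turns the C9 and C7′ arms toward the aryl side and sets C3 (R) and C4 (R).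

Compound list
1 | 4-bromo-1,2-dimethoxybenzene | COc1ccc(Br)cc1OC | starting material
2 | 3-chloro-2-(chloromethyl)prop-1-ene | C=C(CCl)CCl | starting material
3 | (3,4-dimethoxyphenyl)magnesium bromide | COc1ccc([Mg]Br)cc1OC | intermediate
4 | 4-[2-(chloromethyl)prop-2-en-1-yl]-1,2-dimethoxybenzene | COc1ccc(CC(=C)CCl)cc1OC | intermediate
5 | 3,4,5-trimethoxybenzaldehyde | COc1cc(C=O)cc(OC)c1OC | starting material
6 | methyl acrylate | C=CC(=O)OC | starting material
7 | (±)-methyl 2-[hydroxy(3,4,5-trimethoxyphenyl)methyl]prop-2-enoate | COC(=O)C(=C)C(O)c1cc(OC)c(OC)c(OC)c1 | intermediate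
8 | (±)-2-methylidene-1-(3,4,5-trimethoxyphenyl)propane-1,3-diol | OCC(=C)C(O)c1cc(OC)c(OC)c(OC)c1 | intermediate
9 | (±)-2-{[(triisopropylsilyl)oxy]methyl}-1-(3,4,5-trimethoxyphenyl)prop-2-en-1-ol | C=C(CO[Si](C(C)C)(C(C)C)C(C)C)C(O)c1cc(OC)c(OC)c(OC)c1 | intermediate
10 | (1S)-2-{[(triisopropylsilyl)oxy]methyl}-1-(3,4,5-trimethoxyphenyl)prop-2-en-1-ol | C=C(CO[Si](C(C)C)(C(C)C)C(C)C)[C@@H](O)c1cc(OC)c(OC)c(OC)c1 | intermediate
11 | sodium (1S)-2-{[(triisopropylsilyl)oxy]methyl}-1-(3,4,5-trimethoxyphenyl)prop-2-en-1-olate | C=C(CO[Si](C(C)C)(C(C)C)C(C)C)[C@@H]([O-])c1cc(OC)c(OC)c(OC)c1.[Na+] | intermediate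
12 | (S)-2-(3,4-dimethoxybenzyl)allyl 2-{[(triisopropylsilyl)oxy]methyl}-1-(3,4,5-trimethoxyphenyl)allyl ether | COc1ccc(CC(=C)CO[C@@H](c2cc(OC)c(OC)c(OC)c2)C(=C)CO[Si](C(C)C)(C(C)C)C(C)C)cc1OC | intermediate
13 | (2S)-4-(3,4-dimethoxybenzyl)-3-{[(triisopropylsilyl)oxy]methyl}-2-(3,4,5-trimethoxyphenyl)-2,5-dihydrofuran | COc1ccc(CC2=C(CO[Si](C(C)C)(C(C)C)C(C)C)[C@H](c3cc(OC)c(OC)c(OC)c3)OC2)cc1OC | intermediate
14 | [(2S)-4-(3,4-dimethoxybenzyl)-2-(3,4,5-trimethoxyphenyl)-2,5-dihydrofuran-3-yl]methanol | COc1ccc(CC2=C(CO)[C@H](c3cc(OC)c(OC)c(OC)c3)OC2)cc1OC | intermediate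
15 | [(2R,3R,4R)-4-(3,4-dimethoxybenzyl)-2-(3,4,5-trimethoxyphenyl)oxolan-3-yl]methanol | COc1ccc(C[C@H]2CO[C@@H](c3cc(OC)c(OC)c(OC)c3)[C@H]2CO)cc1OC | target

Total step count: 9. Longest linear sequence: 8 (steps 2 to 9).

Steps most likely to fail

Step 7. The disubstituted alkylidene may form too slowly from a 1,1-disubstituted alkene. The catalyst may then decay at 80 °C before the ring closes, and hydride species may move the allyl ether double bonds out of position. The fallback is a relay ring-closing metathesis that sets out from 10 and comes back at 13.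
- Triethyl phosphonoacetate is alkylated with 3,4-dimethoxybenzyl chloride (NaH, THF) to ethyl 2-(diethoxyphosphoryl)-3-(3,4-dimethoxyphenyl)propanoate F1.
- A Horner–Wadsworth–Emmons reaction with hex-5-enal (NaH, THF) gives ethyl 2-(3,4-dimethoxybenzyl)octa-2,7-dienoate F2, of which either alkene geometry serves.
- iBu2AlH gives 2-(3,4-dimethoxybenzyl)octa-2,7-dien-1-ol F3, and an Appel reaction (CBr4, PPh3) gives 4-[2-(bromomethyl)octa-2,7-dien-1-yl]-1,2-dimethoxybenzene F4.
- Alkoxide 11, made from 10 as in step 6, is alkylated with F4 to (S)-2-(3,4-dimethoxybenzyl)octa-2,7-dienyl 2-{[(triisopropylsilyl)oxy]methyl}-1-(3,4,5-trimethoxyphenyl)allyl ether F5.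
- With the same catalyst the ruthenium should load on the monosubstituted terminal alkene, expel cyclopentene and so arrive on C4 as the disubstituted alkylidene. Only the closure onto the C3 methylidene alkene then remains, and this should give 13.

Step 9. Hydrogen uptake at the tetrasubstituted alkene may be slow. Iridium hydrides may shift the double bond toward C5 or isomerise the allylic alcohol to the aldehyde, and either process would erode the facial selectivity. The fallback sets out from 13 and comes back at 15. The silyl group is kept and the alkene is reduced on a metal surface (Rh/Al2O3, 5 wt % Rh, H2 at moderate pressure, EtOAc). The flat ring should adsorb by the face free of the C2 aryl group and give (2R,3R,4R)-4-(3,4-dimethoxybenzyl)-3-{[(triisopropylsilyl)oxy]methyl}-2-(3,4,5-trimethoxyphenyl)oxolane F6. Bu4NF in THF then gives 15.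

Step 5. The two enantiomers may be epoxidised at rates that differ too little, because the aryl group and the CH2OSi arm both crowd the titanium centre. The Lewis acid may also ionise the benzylic alcohol and lower the enantiomeric purity. The fallback is a classical resolution that sets out from 9 and comes back at 10.
- Steglich esterification of 9 with (S)-methoxy(phenyl)acetic acid (DCC, DMAP, CH2Cl2) gives two diastereomers. They are (1S)-2-{[(triisopropylsilyl)oxy]methyl}-1-(3,4,5-trimethoxyphenyl)prop-2-en-1-yl (2S)-methoxy(phenyl)acetate F7 and (1R)-2-{[(triisopropylsilyl)oxy]methyl}-1-(3,4,5-trimethoxyphenyl)prop-2-en-1-yl (2S)-methoxy(phenyl)acetate F8.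
- The two esters are separated by chromatography or crystallisation.
- Comparing the shielding pattern of the two esters should also confirm the configuration at C2.
- Methanolysis of F7 (K2CO3, MeOH) gives 10.

Further compounds
F1 | step 7 | ethyl 2-(diethoxyphosphoryl)-3-(3,4-dimethoxyphenyl)propanoate | CCOC(=O)C(Cc1ccc(OC)c(OC)c1)P(=O)(OCC)OCC
F2 | step 7 | ethyl 2-(3,4-dimethoxybenzyl)octa-2,7-dienoate (E/Z mixture) | CCOC(=O)C(Cc1ccc(OC)c(OC)c1)=CCCCC=C
F3 | step 7 | 2-(3,4-dimethoxybenzyl)octa-2,7-dien-1-ol (E/Z mixture) | OCC(Cc1ccc(OC)c(OC)c1)=CCCCC=C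
F4 | step 7 | 4-[2-(bromomethyl)octa-2,7-dien-1-yl]-1,2-dimethoxybenzene (E/Z mixture) | BrCC(Cc1ccc(OC)c(OC)c1)=CCCCC=C
F5 | step 7 | (S)-2-(3,4-dimethoxybenzyl)octa-2,7-dienyl 2-{[(triisopropylsilyl)oxy]methyl}-1-(3,4,5-trimethoxyphenyl)allyl ether | COc1ccc(CC(=CCCCC=C)CO[C@@H](c2cc(OC)c(OC)c(OC)c2)C(=C)CO[Si](C(C)C)(C(C)C)C(C)C)cc1OC
F6 | step 9 | (2R,3R,4R)-4-(3,4-dimethoxybenzyl)-3-{[(triisopropylsilyl)oxy]methyl}-2-(3,4,5-trimethoxyphenyl)oxolane | COc1ccc(C[C@H]2CO[C@@H](c3cc(OC)c(OC)c(OC)c3)[C@H]2CO[Si](C(C)C)(C(C)C)C(C)C)cc1OC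
F7 | step 5 | (1S)-2-{[(triisopropylsilyl)oxy]methyl}-1-(3,4,5-trimethoxyphenyl)prop-2-en-1-yl (2S)-methoxy(phenyl)acetate | CO[C@H](C(=O)O[C@@H](c1cc(OC)c(OC)c(OC)c1)C(=C)CO[Si](C(C)C)(C(C)C)C(C)C)c1ccccc1
F8 | step 5 | (1R)-2-{[(triisopropylsilyl)oxy]methyl}-1-(3,4,5-trimethoxyphenyl)prop-2-en-1-yl (2S)-methoxy(phenyl)acetate | CO[C@H](C(=O)O[C@H](c1cc(OC)c(OC)c(OC)c1)C(=C)CO[Si](C(C)C)(C(C)C)C(C)C)c1ccccc1
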